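## Structural features

The target, 4-[(2-heptyl-4,6-dimethoxybenzoyl)oxy]-2-methoxy-6-pentylbenzoic acid, is a depside: two benzene rings that share no atom and are joined only by an aryl ester, from the carboxyl carbon on C1 of ring A to the oxygen on C4 of ring B. Ring A carries n-heptyl at C2 and methoxy groups at C4 and C6. Ring B is a benzoic acid with methoxy at C2, the acyloxy group at C4 and n-pentyl at C6, so each of the two carbonyl carbons sits between two ortho substituents. There is no stereocentre and no geometric or axial isomerism, so the problem is one of regiochemistry and chemoselectivity only. The fragile groups are the inter-ring ester, a good acyl donor toward hydroxide, alkoxides and amines, and the electron-rich, doubly ortho-substituted carboxylic acid of ring B, which can lose carbon dioxide in hot acid; the last steps must therefore be neutral. The real difficulty lies in ring B: its two resorcinol-type oxygens must end up different (methyl ether at C2 beside the carboxyl group, ester at C4), and the substituents on C1, C2, C4 and C6 must be placed without regioisomers. A smaller difficulty is acyl transfer from the hindered ring A acid to a phenol of low nucleophilicity. The key step exploits the fact that the C1–C6 edge of ring B (carboxyl carbon next to pentyl carbon) corresponds to an alk-2-ynoate, while C2(OMe)–C3–C4(O)–C5 corresponds to a 1-alkoxy-3-silyloxy diene, so a cyclohexadiene delivers the two oxygens already distinguished.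

## Logic of the disconnections

16 to 15: the O–CH2 bond of a benzyl ester on the ring B carboxyl is added retrosynthetically. A free acid would compete in the acylation step, and a benzyl ester can be removed by hydrogenolysis without acid or base. There is no skeletal gain; the demand is that the last step leaves the aryl ester and the arenes untouched.

15 to 9 and 13: the acyl C–O bond of the inter-ring ester is cut. It is the only bond joining the two halves, so the cut is fully convergent and gives two monocyclic pieces of similar size. The forward step must acylate a weakly nucleophilic phenol with a di-ortho-substituted acid without base, and 9 must carry exactly one free hydroxyl.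

9 to 8: the O–Si bond at C4 of ring B is restored. This is bookkeeping, but it shows that the C4 oxygen arrives masked and distinct from the C2 methyl ether.

8 to 3 and 6 (through 7): the C1–C2 and C5–C6 bonds of ring B are cut after formally adding ethylene back across C2 and C5. This one operation sets all four substituents of ring B and the difference between its two oxygens. The ring is reduced to a six-carbon vinylogous ester derivative and an acyclic eight-carbon ynoate. The atom mapping was checked: the methoxy-bearing terminus of 3 becomes C2, its unsubstituted terminus becomes C5, and the two alkyne carbons of 6 become C1 and C6; the structures are consistent and need no correction. The forward step needs one regiochemical sense of addition and a partner pair that tolerates 150–180 °C.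

3 to 1 (through 2): the O–Si bond of the silyl enol ether is cut. The forward step must deprotonate 1 kinetically at the methylene next to the carbonyl (not at the gamma position), otherwise the two oxygens would exchange roles.

6 to 4 (through 5): the O–CH2 bond of the benzyl ester is cut. The forward alkylation must use a base too weak to isomerise the ynoate to an allenoate.

13 to 10 and 11 (through 12): the bond between the first and second carbon of the heptyl chain is cut. This leaves a purchasable arene that already carries the carboxyl group and both methoxy groups in the right places, so ring A needs no ring synthesis, formylation or oxidation. An aldehyde-based route through the acyl chloride would cost five operations; this costs one. The forward step demands benzylic (lateral) deprotonation of the carboxylate and clean monoalkylation by a primary iodide.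

## Other disconnections considered

Alternative 1: The cut is at C1–C6 and C2–C3 of ring B, at the cyclohexane-1,3-dione oxidation level.
- Forward step: dibenzyl malonate A1 would add in a Michael reaction to (E)-non-3-en-2-one A2 under sodium benzyloxide (NaOCH2Ph, chosen to avoid ester exchange). The methyl ketone enolate would then close the ring by Claisen condensation on one malonate ester to give benzyl 2,4-dioxo-6-pentylcyclohexane-1-carboxylate A3 (racemic, trans). Dehydrogenation would lead to benzyl 2,4-dihydroxy-6-pentylbenzoate A4.
- In favour: cheap reagents, ordinary temperatures, no moisture-sensitive diene, and regiochemistry fixed by the connectivity of A1 and A2. On cost and scalability it is the better plan.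
- Against: A3 is a beta-keto ester that decarboxylates easily, an oxidation step is needed, and A4 has two free hydroxyls. The C4 hydroxyl is the more reactive, so acylation with 13 should go to the right oxygen. The hydrogen-bonded C2 hydroxyl would then have to be methylated with base next to the labile depside ester, or else C4 must be protected, C2 methylated and C4 released.
- Comparison: on structure, the oxygens are differentiated by reactivity after the ring exists, whereas the chosen plan differentiates them by construction. On mechanism, two ionic bond formations and a separate oxidation stand against one pericyclic sequence that delivers the arene directly. On step economy, five linear steps if the late methylation is clean, which equals the chosen plan; two or three more if protection is needed.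

Alternative 2: The cut is at the inter-ring ester C–O bond, with ring A not yet aromatic, plus C1–C2 of ring A.
- Forward step: heating 6-(2,4-dioxoundecyl)-2,2-dimethyl-4H-1,3-dioxin-4-one A5 would release acetone and the acylketene 3,5,7-trioxotetradec-1-en-1-one A6. Phenol 9 would trap A6 to give benzyl 2-methoxy-6-pentyl-4-[(3,5,7-trioxotetradecanoyl)oxy]benzoate A7. Base and then acid would close ring A by aldol condensation and dehydration to give benzyl 4-(2-heptyl-4,6-dihydroxybenzoyl)oxy-2-methoxy-6-pentylbenzoate A8.
- In favour: the ester is made from an unhindered, very electrophilic ketene under neutral conditions, so the hindered acyl transfer of the chosen step 6 is avoided. On that single point it is the better plan.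
- Against: A5 needs several steps of dioxinone acylation chemistry. A7 is an activated aryl ester of a beta-keto acid, and during the base-mediated cyclisation it could expel the phenoxide (pyranone formation) in competition with the aldol. A8 then needs two O-methylations, one at a hydrogen-bonded hydroxyl, with base in the presence of the depside ester.
- Comparison: on structure, it still depends on 9, so it replaces only steps 5 and 6 and not the ring B construction. On mechanism, it is the more elegant ester formation but has more competing pathways after it. On step economy, at least five operations for ring A and the ester, against two in the chosen plan.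

Alternative 3: The cut is at C2–C3 and C4–C5 of ring A.
- Forward step: benzyl 6-heptyl-4-methoxy-2-oxo-2H-pyran-5-carboxylate A9 and 1,1-dimethoxyethene A10 would undergo (4+2) cycloaddition, the nucleophilic CH2 of A10 bonding to the electrophilic C6 of the pyrone. Loss of carbon dioxide and then methanol would give benzyl 2-heptyl-4,6-dimethoxybenzoate A11, and hydrogenolysis would give 13.
- In favour: regiochemistry is under electronic control, both methoxy groups are placed without any selective methylation, and the approach would be the better one if ring A needed a substitution pattern for which no purchasable arene exists.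
- Against: A9 must itself be assembled (a beta-keto ester, a malonyl unit, and a regioselective O-methylation of an ambident hydroxypyrone). A10 is moisture-sensitive, and an extra hydrogenolysis is needed before coupling.
- Comparison: on structure, it addresses ring A, the easier half, and leaves the oxygen differentiation of ring B unsolved. On mechanism, it is the same class as the chosen key step (cycloaddition followed by extrusion and aromatisation), so it is the equal of the chosen plan in regiocontrol. On step economy, about five steps to 13 against one.

Key step: step 3

Remark on the chemistry: the target has no stereocentre, so no stereocontrol is required; 10 (orsellinic acid dimethyl ether) is taken as a purchasable compound; salts that exist only until aqueous work-up are not numbered.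

## Route

Step 1
Reactants: 1 3-methoxycyclohex-2-en-1-one
Product: 3 1-methoxy-3-(trimethylsilyloxy)cyclohexa-1,3-diene, via lithium dienolate 2 (not isolated)
Conditions: LDA, THF, −78 °C; TMSCl, −78 °C → rt; non-aqueous work-up (pentane, filtration, distillation)
Reagents that add atoms: chlorotrimethylsilane, C[Si](C)(C)Cl
Why: Kinetic deprotonation of the vinylogous ester by LDA at −78 °C takes place at the methylene next to the carbonyl and not at the gamma position, giving the cross-conjugated dienolate 2, which is O-silylated by the hard electrophile TMSCl (silyl enol ether formation). The work-up avoids water because 3 hydrolyses easily.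

Step 2
Reactants: 4 oct-2-ynoic acid
Product: 6 benzyl oct-2-ynoate, via potassium oct-2-ynoate 5 (not isolated)
Conditions: BnBr, KHCO3, DMF, rt
Reagents that add atoms: benzyl bromide, BrCc1ccccc1
Why: SN2 O-alkylation of a carboxylate by benzyl bromide in a dipolar aprotic solvent; hydrogencarbonate deprotonates the acidic alkynoic acid but is too weak to isomerise the ynoate to the allenoate.

Step 3
Reactants: 3 1-methoxy-3-(trimethylsilyloxy)cyclohexa-1,3-diene; 6 benzyl oct-2-ynoate
Product: 8 benzyl 2-methoxy-6-pentyl-4-(trimethylsilyloxy)benzoate, via bicyclo[2.2.2]octadiene adduct 7 (not isolated)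
Conditions: 3 (2 equiv), neat, Ar, 150 → 180 °C, ethylene vented
Reagents that add atoms: none
Why: Alder–Rickert reaction. Diene 3 is doubly oxygen-activated and its HOMO is largest at the unsubstituted terminus (direct donation from the silyloxy group, vinylogous donation from the methoxy group), while the LUMO of ynoate 6 is largest at the beta carbon; a concerted, asynchronous normal-demand (4+2) cycloaddition therefore joins the unsubstituted terminus of 3 to the pentyl-bearing carbon and the methoxy-bearing terminus to the ester-bearing carbon, giving bicyclo[2.2.2]octadiene 7. At the same temperature 7 undergoes retro-(4+2) loss of its saturated two-carbon bridge as ethylene, an irreversible step driven by aromatisation and escape of a gas. Ring B is thus closed by an intermolecular (4+2) annulation that makes both new sigma bonds (C1–C2 and C5–C6) at once, not by end-to-end cyclisation of a chain; the closest known reaction type is the Alder–Rickert synthesis of resorcylate monoethers from 1-alkoxy-3-silyloxycyclohexa-1,3-dienes and alk-2-ynoates. No stereocentre is created in 8: the two bridgehead centres of 7 form as a racemate and are erased on aromatisation. The selectivity needed is regiochemical (methoxy carbon next to the ester carbon), and it is secured by the matched polarisation of the two partners, which should outweigh the small steric preference for the opposite orientation. The excess of 3 allows for its thermal 1,5-hydrogen shift and adventitious hydrolysis, and partial loss of the silyl group is harmless because step 4 removes it.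

Step 4
Reactants: 8 benzyl 2-methoxy-6-pentyl-4-(trimethylsilyloxy)benzoate
Product: 9 benzyl 4-hydroxy-2-methoxy-6-pentylbenzoate
Conditions: 1 M HCl, THF, rt (on crude 8)
Reagents that add atoms: none
Why: Acid-catalysed solvolysis of an aryl trimethylsilyl ether at silicon is fast at room temperature; the benzyl ester and the aryl methyl ether are inert to dilute acid.

Step 5
Reactants: 10 2,4-dimethoxy-6-methylbenzoic acid; 11 1-iodohexane
Product: 13 2-heptyl-4,6-dimethoxybenzoic acid, via benzylic dianion 12 (not isolated)
Conditions: LDA (2.2 equiv), THF, −78 → 0 °C; 11, −78 °C → rt; 1 M HCl work-up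
Reagents that add atoms: none
Why: Lateral lithiation of an ortho-toluic acid: the first equivalent of LDA gives the carboxylate and the second removes a proton from the ortho methyl group, whose anion is stabilised by the neighbouring carboxylate; both ring positions ortho to the carboxylate are blocked and LDA does not metalate anisole-type C–H bonds. The benzylic carbanion of 12 is far more nucleophilic than the carboxylate oxygen and is alkylated by the primary iodide (SN2 C-alkylation of a toluate dianion).

Step 6
Reactants: 13 2-heptyl-4,6-dimethoxybenzoic acid; 9 benzyl 4-hydroxy-2-methoxy-6-pentylbenzoate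
Product: 15 benzyl 4-[(2-heptyl-4,6-dimethoxybenzoyl)oxy]-2-methoxy-6-pentylbenzoate, via mixed trifluoroacetic anhydride 14 (not isolated)
Conditions: TFAA, toluene, 0 °C → rt
Reagents that add atoms: none
Why: Mixed-anhydride esterification, the standard depside-forming method: TFAA converts the acid into acyl trifluoroacetate 14, which for an electron-rich di-ortho-substituted benzoic acid ionises readily toward an acylium ion that is not hampered by the ortho groups and acylates the only free hydroxyl of 9. No base is present, so neither ester is at risk.

Step 7
Reactants: 15 benzyl 4-[(2-heptyl-4,6-dimethoxybenzoyl)oxy]-2-methoxy-6-pentylbenzoate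
Product: 16 4-[(2-heptyl-4,6-dimethoxybenzoyl)oxy]-2-methoxy-6-pentylbenzoic acid
Conditions: H2 (1 atm), 10% Pd/C, EtOAc, rt
Reagents that add atoms: none
Why: Hydrogenolysis of the benzylic C–O bond on Pd/C at neutral pH; the aryl ester, the aryl ethers and the arenes are not reduced under these conditions, and neither acid nor base touches the depside link or the decarboxylation-prone acid.

## Compound list

1 | 3-methoxycyclohex-2-en-1-one | COC1=CC(=O)CCC1 | starting material
2 | lithium 5-methoxycyclohexa-1,5-dien-1-olate (not isolated) | [Li+].[O-]C1=CCCC(OC)=C1 | intermediate
3 | 1-methoxy-3-(trimethylsilyloxy)cyclohexa-1,3-diene | COC1=CC(O[Si](C)(C)C)=CCC1 | intermediate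
4 | oct-2-ynoic acid | CCCCCC#CC(=O)O | starting material
5 | potassium oct-2-ynoate (not isolated) | CCCCCC#CC(=O)[O-].[K+] | intermediate
6 | benzyl oct-2-ynoate | CCCCCC#CC(=O)OCc1ccccc1 | intermediate
7 | benzyl 1-methoxy-3-pentyl-5-(trimethylsilyloxy)bicyclo[2.2.2]octa-2,5-diene-2-carboxylate (racemic, not isolated) | COC12CCC(C(CCCCC)=C1C(=O)OCc1ccccc1)C(O[Si](C)(C)C)=C2 | intermediate
8 | benzyl 2-methoxy-6-pentyl-4-(trimethylsilyloxy)benzoate | CCCCCc1cc(O[Si](C)(C)C)cc(OC)c1C(=O)OCc1ccccc1 | intermediate
9 | benzyl 4-hydroxy-2-methoxy-6-pentylbenzoate | CCCCCc1cc(O)cc(OC)c1C(=O)OCc1ccccc1 | intermediate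
10 | 2,4-dimethoxy-6-methylbenzoic acid | Cc1cc(OC)cc(OC)c1C(=O)O | starting material
11 | 1-iodohexane | CCCCCCI | starting material
12 | lithium 2-(lithiomethyl)-4,6-dimethoxybenzoate, the benzylic dianion (not isolated) | [Li+].[Li+].[CH2-]c1cc(OC)cc(OC)c1C(=O)[O-] | intermediate
13 | 2-heptyl-4,6-dimethoxybenzoic acid | CCCCCCCc1cc(OC)cc(OC)c1C(=O)O | intermediate
14 | 2-heptyl-4,6-dimethoxybenzoic trifluoroacetic anhydride (not isolated) | CCCCCCCc1cc(OC)cc(OC)c1C(=O)OC(=O)C(F)(F)F | intermediate
15 | benzyl 4-[(2-heptyl-4,6-dimethoxybenzoyl)oxy]-2-methoxy-6-pentylbenzoate | CCCCCCCc1cc(OC)cc(OC)c1C(=O)Oc1cc(CCCCC)c(C(=O)OCc2ccccc2)c(OC)c1 | intermediate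
16 | 4-[(2-heptyl-4,6-dimethoxybenzoyl)oxy]-2-methoxy-6-pentylbenzoic acid | CCCCCCCc1cc(OC)cc(OC)c1C(=O)Oc1cc(CCCCC)c(C(=O)O)c(OC)c1 | target

## Step count and least certain steps

Total step count: 7. Longest linear sequence: 5 steps (steps 1, 3, 4, 6, 7 from 1; the branch from 4 through steps 2, 3, 4, 6, 7 is equally long).

Step 3 (key step). Most likely to go wrong: incomplete cycloaddition, because a beta-alkyl ynoate is a sluggish dienophile and, at the temperature it needs, the diene may be used up by 1,5-hydrogen shift, desilylation or oligomerisation; erosion of regioselectivity at high temperature is a lesser concern. Fallback, setting out from 6 and returning at 8: the cyclic diene is replaced by a more nucleophilic acyclic ketene-acetal diene that aromatises by loss of methanol rather than ethylene. The known vinylogous ester 4,4-dimethoxybut-3-en-2-one F1 is enol-silylated (TMSOTf, Et3N, Et2O, 0 °C) to 1,1-dimethoxy-3-(trimethylsilyloxy)buta-1,3-diene F2. F2 and 6 in toluene or xylene at 110–140 °C should give, with the same electronic regiocontrol, benzyl 6,6-dimethoxy-2-pentyl-4-(trimethylsilyloxy)cyclohexa-1,4-diene-1-carboxylate F3, which is not isolated and eliminates methanol to give 8. The route resumes at step 4.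

Step 5. Most likely to go wrong: incomplete second deprotonation, or quenching of the benzylic anion by elimination from the iodide, so that unchanged 10 accompanies 13 and the two acids are hard to separate; O-alkylation of the carboxylate is a minor competing path. Fallback, setting out from 11 and returning at 13: the chain is attached by olefination and the carboxyl carbon is introduced afterwards.
- 11 and PPh3 (MeCN, reflux) give hexyltriphenylphosphonium iodide F4.
- KOtBu in THF converts F4 into hexylidenetriphenylphosphorane F5, which in a Wittig reaction olefinates 3,5-dimethoxybenzaldehyde F6 to 1-(hept-1-en-1-yl)-3,5-dimethoxybenzene F7 (E/Z mixture, of no consequence).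
- Hydrogenation (H2, Pd/C, EtOAc) gives 1-heptyl-3,5-dimethoxybenzene F8.
- Vilsmeier–Haack formylation (POCl3, DMF) at the position ortho to the chain and para to a methoxy group gives 2-heptyl-4,6-dimethoxybenzaldehyde F9.
- Pinnick oxidation (NaClO2, NaH2PO4, 2-methylbut-2-ene, tBuOH/H2O) returns to 13.

Step 6. Most likely to go wrong: slow acyl transfer to the electron-poor phenol, which would let O-trifluoroacetylation of 9, symmetric anhydride formation, or Friedel–Crafts self-acylation of the electron-rich ring A by the acylium ion compete. Fallback, setting out from 13 and returning at 15: the activation is moved from acid to base. Oxalyl chloride with catalytic DMF in CH2Cl2 converts 13 into 2-heptyl-4,6-dimethoxybenzoyl chloride F10, which is isolated free of acid and then added to 9 with Et3N and catalytic DMAP in CH2Cl2; addition–elimination through the acylpyridinium should give 15.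

## Further compounds

F1 | step 3 | 4,4-dimethoxybut-3-en-2-one | CC(=O)C=C(OC)OC
F2 | step 3 | 1,1-dimethoxy-3-(trimethylsilyloxy)buta-1,3-diene | COC(OC)=CC(=C)O[Si](C)(C)C
F3 | step 3 | benzyl 6,6-dimethoxy-2-pentyl-4-(trimethylsilyloxy)cyclohexa-1,4-diene-1-carboxylate | CCCCCC1=C(C(=O)OCc2ccccc2)C(OC)(OC)C=C(O[Si](C)(C)C)C1
F4 | step 5 | hexyltriphenylphosphonium iodide | CCCCCC[P+](c1ccccc1)(c1ccccc1)c1ccccc1.[I-]
F5 | step 5 | hexylidenetriphenylphosphorane | CCCCCC=P(c1ccccc1)(c1ccccc1)c1ccccc1
F6 | step 5 | 3,5-dimethoxybenzaldehyde | COc1cc(C=O)cc(OC)c1
F7 | step 5 | 1-(hept-1-en-1-yl)-3,5-dimethoxybenzene (E/Z mixture) | CCCCCC=Cc1cc(OC)cc(OC)c1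
F8 | step 5 | 1-heptyl-3,5-dimethoxybenzene | CCCCCCCc1cc(OC)cc(OC)c1
F9 | step 5 | 2-heptyl-4,6-dimethoxybenzaldehyde | CCCCCCCc1cc(OC)cc(OC)c1C=O
F10 | step 6 | 2-heptyl-4,6-dimethoxybenzoyl chloride | CCCCCCCc1cc(OC)cc(OC)c1C(Cl)=O
A1 | alternative 1 | dibenzyl malonate | O=C(CC(=O)OCc1ccccc1)OCc1ccccc1
A2 | alternative 1 | (E)-non-3-en-2-one | CCCCC/C=C/C(C)=O
A3 | alternative 1 | benzyl 2,4-dioxo-6-pentylcyclohexane-1-carboxylate (racemic, trans drawn) | CCCCC[C@@H]1CC(=O)CC(=O)[C@H]1C(=O)OCc1ccccc1
A4 | alternative 1 | benzyl 2,4-dihydroxy-6-pentylbenzoate | CCCCCc1cc(O)cc(O)c1C(=O)OCc1ccccc1
A5 | alternative 2 | 6-(2,4-dioxoundecyl)-2,2-dimethyl-4H-1,3-dioxin-4-one | CCCCCCCC(=O)CC(=O)CC1=CC(=O)OC(C)(C)O1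
A6 | alternative 2 | 3,5,7-trioxotetradec-1-en-1-one | CCCCCCCC(=O)CC(=O)CC(=O)C=C=O
A7 | alternative 2 | benzyl 2-methoxy-6-pentyl-4-[(3,5,7-trioxotetradecanoyl)oxy]benzoate | CCCCCCCC(=O)CC(=O)CC(=O)CC(=O)Oc1cc(CCCCC)c(C(=O)OCc2ccccc2)c(OC)c1
A8 | alternative 2 | benzyl 4-(2-heptyl-4,6-dihydroxybenzoyl)oxy-2-methoxy-6-pentylbenzoate | CCCCCCCc1cc(O)cc(O)c1C(=O)Oc1cc(CCCCC)c(C(=O)OCc2ccccc2)c(OC)c1
A9 | alternative 3 | benzyl 6-heptyl-4-methoxy-2-oxo-2H-pyran-5-carboxylate | CCCCCCCC1=C(C(=O)OCc2ccccc2)C(OC)=CC(=O)O1
A10 | alternative 3 | 1,1-dimethoxyethene | C=C(OC)OC
A11 | alternative 3 | benzyl 2-heptyl-4,6-dimethoxybenzoate | CCCCCCCc1cc(OC)cc(OC)c1C(=O)OCc1ccccc1
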